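Ring A is numbered C1 (carries the propanoyl chain), C2 (OH), C3 and C4 (H), C5 (carries the aroyl carbon C10) and C6 (OH). It is a 2-alkylresorcinol whose ketone sits ortho to O6 and para to O2, the pattern left by a 1-alkoxy-1,3-bis(silyloxy)diene adding to an ynone. Ring A is therefore cut at C3–C4 and C5–C6. One cycloaddition–aromatisation of the 2-allyl diene 4 with the N-Boc dichloropyrrolyl ethynyl ketone 11 should build the benzene ring with every substituent in place. The allyl group then becomes a pyridyl thioester that C-acylates 2,3-dichloropyrrole.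

Key step: step 6

Remark: 2, 3 and 4 are used as mixtures of double-bond isomers and 10 and 12 are racemic transients, none of which matters for the achiral target; 2,3-dichloro-1H-pyrrole 20 is assumed to be acid- and air-sensitive and is handled only as a cold, dilute solution.

Step 1
Reactants: 1 ethyl 2-acetylpent-4-enoate (ethyl 2-allylacetoacetate, racemic)
Product: 2 ethyl 2-allyl-3-(trimethylsilyloxy)but-2-enoate (E/Z mixture)
Conditions: Me3SiCl, Et3N, toluene, 20 °C, 72 h; filter, distil
Reagents that add atoms: chlorotrimethylsilane, C[Si](C)(C)Cl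
Why: Soft enolisation and O-silylation of a β-keto ester (silyl enol ether formation) takes place at the ketone oxygen, and the α-allyl group should only slow it.

Step 2
Reactants: 2 ethyl 2-allyl-3-(trimethylsilyloxy)but-2-enoate
Product: 4 2-allyl-1-ethoxy-1,3-bis(trimethylsilyloxy)buta-1,3-diene (mixture of ketene acetal geometries), via lithium dienolate 3 (not isolated)
Conditions: LiN(iPr)2 (commercial solution), THF, −78 °C; Me3SiCl, −78 → 20 °C; pentane, filter under argon, used crude
Reagents that add atoms: chlorotrimethylsilane, C[Si](C)(C)Cl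
Why: The amide base should remove the vinylogous γ-proton of the methyl group, which is the most acidic C–H, and O-silylation of dienolate 3 gives the ketene silyl acetal (standard preparation of 1-alkoxy-1,3-bis(silyloxy)dienes).

Step 3
Reactants: 5 4,5-dichloro-1H-pyrrole-2-carboxylic acid
Product: 7 4,5-dichloro-N-methoxy-N-methyl-1H-pyrrole-2-carboxamide, via acyl imidazolide 6 (not isolated)
Conditions: CDI, THF, 20 °C until CO2 evolution ends; MeNHOMe·HCl, 20 °C
Reagents that add atoms: N,O-dimethylhydroxylamine hydrochloride, CNOC.Cl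
Why: Activation with carbonyldiimidazole and aminolysis of the acyl imidazolide (Weinreb amide formation) is mild enough to leave the pyrrole N–H and both C–Cl bonds untouched.

Step 4
Reactants: 7 4,5-dichloro-N-methoxy-N-methyl-1H-pyrrole-2-carboxamide
Product: 8 tert-butyl 2,3-dichloro-5-[methoxy(methyl)carbamoyl]pyrrole-1-carboxylate
Conditions: Boc2O, DMAP (cat.), MeCN, 20 °C
Reagents that add atoms: di-tert-butyl dicarbonate, CC(C)(C)OC(=O)OC(=O)OC(C)(C)C
Why: DMAP-catalysed N-tert-butoxycarbonylation of the acidic acylpyrrole N–H removes the only proton that would later quench the Grignard reagent and the ketene acetal.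

Step 5
Reactants: 8 tert-butyl 2,3-dichloro-5-[methoxy(methyl)carbamoyl]pyrrole-1-carboxylate; 9 ethynylmagnesium bromide
Product: 11 tert-butyl 2,3-dichloro-5-propioloylpyrrole-1-carboxylate, via magnesium hemiaminal chelate 10 (not isolated)
Conditions: HC≡CMgBr (0.5 M in THF), THF, −20 → 0 °C; inverse quench into cold 1 M HCl
Reagents that add atoms: none
Why: In this Weinreb ketone synthesis the chelated tetrahedral adduct 10 should prevent a second addition, and the acidic inverse quench keeps the released amine protonated so that it cannot add to the ynone.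

Step 6
Reactants: 4 2-allyl-1-ethoxy-1,3-bis(trimethylsilyloxy)buta-1,3-diene (1.5 equiv); 11 tert-butyl 2,3-dichloro-5-propioloylpyrrole-1-carboxylate
Product: 14 tert-butyl 5-(3-allyl-2,4-dihydroxybenzoyl)-2,3-dichloropyrrole-1-carboxylate, via cyclohexadiene cycloadduct 12 (not isolated), via aryl trimethylsilyl ether 13 (not isolated)
Conditions: toluene, −78 → 20 °C (45 °C if slow); then 1 M HCl, THF, 0 °C, 15 min
Reagents that add atoms: none
Why: The electron-rich diene 4 (largest HOMO coefficient at its CH2 terminus) and the electron-poor ynone 11 (largest LUMO coefficient at the alkyne CH) should combine in a polarised Diels–Alder reaction, or in its stepwise limit a Mukaiyama–Michael addition followed by Claisen-type attack of the allenolate on the silylated ester carbon, to give the 1,4-cyclohexadiene 12. The closest known reaction type is the resorcinol synthesis from 1-alkoxy-1,3-bis(silyloxy)butadienes and acetylenic ketones or esters. Ring A is closed by a suprafacial [4+2] cycloaddition that forms C3–C4 and C5–C6; in the stepwise limit the second bond forms by a 6-(enolexo)-exo-trig closure. The ketal carbon of 12 is a transient racemic centre that disappears when Me3SiOEt is lost on aromatisation, so no stereocentre has to be controlled. The step needs regioselectivity, and polarity matching secures it: the nucleophilic CH2 terminus meets the β-carbon of the ynone and the ketene acetal carbon meets the α-carbon, which places C10 ortho to O6 and para to O2 with the allyl group between the two oxygens. No Lewis acid is present, so the allyl group and the N-Boc carbamate should stay untouched, and the brief cold acid wash should cleave only the aryl silyl ether of 13.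

Step 7
Reactants: 14 tert-butyl 5-(3-allyl-2,4-dihydroxybenzoyl)-2,3-dichloropyrrole-1-carboxylate
Product: 15 tert-butyl 5-[3-allyl-2,4-bis(tert-butoxycarbonyloxy)benzoyl]-2,3-dichloropyrrole-1-carboxylate
Conditions: Boc2O (2.5 equiv), DMAP (cat.), Et3N, CH2Cl2, 20 °C
Reagents that add atoms: di-tert-butyl dicarbonate, CC(C)(C)OC(=O)OC(=O)OC(C)(C)C
Why: DMAP-catalysed O-tert-butoxycarbonylation masks both phenols, which would otherwise consume borane, be oxidised and lactonise onto the later activated ester, with groups that leave in the same final operation as the N-Boc group.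

Step 8
Reactants: 15 tert-butyl 5-[3-allyl-2,4-bis(tert-butoxycarbonyloxy)benzoyl]-2,3-dichloropyrrole-1-carboxylate
Product: 17 tert-butyl 5-[2,4-bis(tert-butoxycarbonyloxy)-3-(3-hydroxypropyl)benzoyl]-2,3-dichloropyrrole-1-carboxylate, via alkylborane 16 (not isolated)
Conditions: 9-BBN (1.3 equiv), THF, 0 → 20 °C; then 30% H2O2, pH 7 phosphate buffer, 0 → 20 °C
Reagents that add atoms: hydrogen peroxide, OO
Why: Brown hydroboration–oxidation with 9-BBN is anti-Markovnikov on the terminal alkene and far faster than reduction of the hindered diaryl ketone, the carbamate or the carbonates, and buffered peroxide oxidises the C–B bond without base that would cleave the Boc groups.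

Step 9
Reactants: 17 tert-butyl 5-[2,4-bis(tert-butoxycarbonyloxy)-3-(3-hydroxypropyl)benzoyl]-2,3-dichloropyrrole-1-carboxylate
Product: 18 3-[2,6-bis(tert-butoxycarbonyloxy)-3-(1-tert-butoxycarbonyl-4,5-dichloropyrrole-2-carbonyl)phenyl]propanoic acid
Conditions: TEMPO (cat.), PhI(OAc)2 (2.2 equiv), MeCN/H2O, 20 °C
Reagents that add atoms: water, O
Why: Oxoammonium-mediated oxidation (TEMPO with PhI(OAc)2 in aqueous acetonitrile) takes the primary alcohol through the aldehyde hydrate to the acid under near-neutral conditions that carbonates and the carbamate tolerate.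

Step 10
Reactants: 18 3-[2,6-bis(tert-butoxycarbonyloxy)-3-(1-tert-butoxycarbonyl-4,5-dichloropyrrole-2-carbonyl)phenyl]propanoic acid
Product: 19 S-pyridin-2-yl 3-[2,6-bis(tert-butoxycarbonyloxy)-3-(1-tert-butoxycarbonyl-4,5-dichloropyrrole-2-carbonyl)phenyl]propanethioate
Conditions: 2,2'-dipyridyl disulfide, PPh3, CH2Cl2, 20 °C
Reagents that add atoms: 2,2'-dipyridyl disulfide, c1ccc(SSc2ccccn2)nc1
Why: The Mukaiyama redox condensation gives the 2-pyridyl thioester under neutral conditions, and the masked ortho phenols cannot close to a dihydrocoumarin.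

Step 11
Reactants: 5 4,5-dichloro-1H-pyrrole-2-carboxylic acid
Product: 20 2,3-dichloro-1H-pyrrole
Conditions: Ag2CO3 (10 mol %), AcOH (5 mol %), DMSO, 120 °C, argon; water/pentane partition, NaHCO3 wash, dried solution kept at −20 °C and used the same day
Reagents that add atoms: none
Why: Silver-catalysed protodecarboxylation of a heteroarene-2-carboxylic acid (silver carboxylate, loss of CO2, protonolysis of the aryl–silver bond) is favoured by the α-nitrogen and the electron-withdrawing chlorines and frees the α-carbon that is to be acylated.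

Step 12
Reactants: 19 S-pyridin-2-yl 3-[2,6-bis(tert-butoxycarbonyloxy)-3-(1-tert-butoxycarbonyl-4,5-dichloropyrrole-2-carbonyl)phenyl]propanethioate; 20 2,3-dichloro-1H-pyrrole (3 equiv)
Product: 22 tert-butyl 5-[2,4-bis(tert-butoxycarbonyloxy)-3-[3-(4,5-dichloro-1H-pyrrol-2-yl)-3-oxopropyl]benzoyl]-2,3-dichloropyrrole-1-carboxylate, via (2,3-dichloropyrrol-1-yl)magnesium chloride 21 (not isolated)
Conditions: 20, MeMgCl, toluene/THF, 0 °C; then 19, −78 → −20 °C; aq. NH4Cl
Reagents that add atoms: none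
Why: In this C-acylation of a pyrrolylmagnesium halide by a 2-pyridyl thioester, magnesium chelation between the pyridine nitrogen and the thioester carbonyl should deliver the acyl group to the only free α-carbon (the other is blocked by chlorine), while the weakly nucleophilic reagent leaves the diaryl ketone, carbamate and carbonates alone at low temperature.

Step 13
Reactants: 22 tert-butyl 5-[2,4-bis(tert-butoxycarbonyloxy)-3-[3-(4,5-dichloro-1H-pyrrol-2-yl)-3-oxopropyl]benzoyl]-2,3-dichloropyrrole-1-carboxylate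
Product: 23 dihydrotetrachlorizine, 3-[3-(4,5-dichloro-1H-pyrrole-2-carbonyl)-2,6-dihydroxyphenyl]-1-(4,5-dichloro-1H-pyrrol-2-yl)propan-1-one
Conditions: TFA/CH2Cl2 (1:3), anisole, 0 → 20 °C
Reagents that add atoms: none
Why: Acidolysis of the tert-butyl carbamate and both tert-butyl carbonates (loss of isobutene and CO2) frees the N–H and both phenols in one operation, with anisole trapping tert-butyl cations before they can alkylate ring A.

Compound list
1 | ethyl 2-acetylpent-4-enoate (racemic) | CCOC(=O)C(CC=C)C(C)=O | starting material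
2 | ethyl 2-allyl-3-(trimethylsilyloxy)but-2-enoate (E/Z mixture) | CCOC(=O)C(CC=C)=C(C)O[Si](C)(C)C | intermediate
3 | lithium 2-allyl-1-ethoxy-3-(trimethylsilyloxy)buta-1,3-dien-1-olate (isomer mixture) | [Li]OC(OCC)=C(CC=C)C(=C)O[Si](C)(C)C | intermediate
4 | 2-allyl-1-ethoxy-1,3-bis(trimethylsilyloxy)buta-1,3-diene (isomer mixture) | C=C(O[Si](C)(C)C)C(CC=C)=C(OCC)O[Si](C)(C)C | intermediate
5 | 4,5-dichloro-1H-pyrrole-2-carboxylic acid | O=C(O)c1cc(Cl)c(Cl)[nH]1 | starting material
6 | (4,5-dichloro-1H-pyrrol-2-yl)(imidazol-1-yl)methanone | O=C(c1cc(Cl)c(Cl)[nH]1)n1ccnc1 | intermediate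
7 | 4,5-dichloro-N-methoxy-N-methyl-1H-pyrrole-2-carboxamide | CON(C)C(=O)c1cc(Cl)c(Cl)[nH]1 | intermediate
8 | tert-butyl 2,3-dichloro-5-[methoxy(methyl)carbamoyl]pyrrole-1-carboxylate | CON(C)C(=O)c1cc(Cl)c(Cl)n1C(=O)OC(C)(C)C | intermediate
9 | ethynylmagnesium bromide | C#C[Mg]Br | starting material
10 | bromomagnesium alkoxide of tert-butyl 2,3-dichloro-5-[1-hydroxy-1-[methoxy(methyl)amino]prop-2-ynyl]pyrrole-1-carboxylate (racemic) | C#CC(O[Mg]Br)(N(C)OC)c1cc(Cl)c(Cl)n1C(=O)OC(C)(C)C | intermediate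
11 | tert-butyl 2,3-dichloro-5-propioloylpyrrole-1-carboxylate | C#CC(=O)c1cc(Cl)c(Cl)n1C(=O)OC(C)(C)C | intermediate
12 | tert-butyl 5-[5-allyl-6-ethoxy-4,6-bis(trimethylsilyloxy)cyclohexa-1,4-diene-1-carbonyl]-2,3-dichloropyrrole-1-carboxylate (racemic) | C=CCC1=C(O[Si](C)(C)C)CC=C(C(=O)c2cc(Cl)c(Cl)n2C(=O)OC(C)(C)C)C1(OCC)O[Si](C)(C)C | intermediate
13 | tert-butyl 5-[3-allyl-2-hydroxy-4-(trimethylsilyloxy)benzoyl]-2,3-dichloropyrrole-1-carboxylate | C=CCc1c(O[Si](C)(C)C)ccc(C(=O)c2cc(Cl)c(Cl)n2C(=O)OC(C)(C)C)c1O | intermediate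
14 | tert-butyl 5-(3-allyl-2,4-dihydroxybenzoyl)-2,3-dichloropyrrole-1-carboxylate | C=CCc1c(O)ccc(C(=O)c2cc(Cl)c(Cl)n2C(=O)OC(C)(C)C)c1O | intermediate
15 | tert-butyl 5-[3-allyl-2,4-bis(tert-butoxycarbonyloxy)benzoyl]-2,3-dichloropyrrole-1-carboxylate | C=CCc1c(OC(=O)OC(C)(C)C)ccc(C(=O)c2cc(Cl)c(Cl)n2C(=O)OC(C)(C)C)c1OC(=O)OC(C)(C)C | intermediate
16 | tert-butyl 5-[3-[3-(9-borabicyclo[3.3.1]nonan-9-yl)propyl]-2,4-bis(tert-butoxycarbonyloxy)benzoyl]-2,3-dichloropyrrole-1-carboxylate | CC(C)(C)OC(=O)Oc1ccc(C(=O)c2cc(Cl)c(Cl)n2C(=O)OC(C)(C)C)c(OC(=O)OC(C)(C)C)c1CCCB1C2CCCC1CCC2 | intermediate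
17 | tert-butyl 5-[2,4-bis(tert-butoxycarbonyloxy)-3-(3-hydroxypropyl)benzoyl]-2,3-dichloropyrrole-1-carboxylate | OCCCc1c(OC(=O)OC(C)(C)C)ccc(C(=O)c2cc(Cl)c(Cl)n2C(=O)OC(C)(C)C)c1OC(=O)OC(C)(C)C | intermediate
18 | 3-[2,6-bis(tert-butoxycarbonyloxy)-3-(1-tert-butoxycarbonyl-4,5-dichloropyrrole-2-carbonyl)phenyl]propanoic acid | OC(=O)CCc1c(OC(=O)OC(C)(C)C)ccc(C(=O)c2cc(Cl)c(Cl)n2C(=O)OC(C)(C)C)c1OC(=O)OC(C)(C)C | intermediate
19 | S-pyridin-2-yl 3-[2,6-bis(tert-butoxycarbonyloxy)-3-(1-tert-butoxycarbonyl-4,5-dichloropyrrole-2-carbonyl)phenyl]propanethioate | O=C(CCc1c(OC(=O)OC(C)(C)C)ccc(C(=O)c2cc(Cl)c(Cl)n2C(=O)OC(C)(C)C)c1OC(=O)OC(C)(C)C)Sc1ccccn1 | intermediate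
20 | 2,3-dichloro-1H-pyrrole | Clc1cc[nH]c1Cl | intermediate
21 | (2,3-dichloropyrrol-1-yl)magnesium chloride | Cl[Mg]n1ccc(Cl)c1Cl | intermediate
22 | tert-butyl 5-[2,4-bis(tert-butoxycarbonyloxy)-3-[3-(4,5-dichloro-1H-pyrrol-2-yl)-3-oxopropyl]benzoyl]-2,3-dichloropyrrole-1-carboxylate | O=C(CCc1c(OC(=O)OC(C)(C)C)ccc(C(=O)c2cc(Cl)c(Cl)n2C(=O)OC(C)(C)C)c1OC(=O)OC(C)(C)C)c1cc(Cl)c(Cl)[nH]1 | intermediate
23 | dihydrotetrachlorizine | O=C(CCc1c(O)ccc(C(=O)c2cc(Cl)c(Cl)[nH]2)c1O)c1cc(Cl)c(Cl)[nH]1 | target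

Total step count: 13.
Longest linear sequence: 10 steps (5 → 7 → 8 → 11 → 14 → 15 → 17 → 18 → 19 → 22 → 23; steps 3, 4, 5, 6, 7, 8, 9, 10, 12 and 13).

Steps most likely to fail

Step 6. The diene may be protodesilylated or polymerise before it reacts, the sequence may stop at an open-chain Michael adduct that does not close, or the N-Boc group may be lost from the activated ynone. The fallback brings ring A in ready-made; it sets out from Weinreb amide 8 and comes back to the route at 15. Commercial 1,3-bis(methoxymethoxy)benzene (COCOc1cccc(OCOC)c1) would be lithiated between the two oxygens (n-BuLi, THF, 0 °C) to [2,6-bis(methoxymethoxy)phenyl]lithium F1. Allylation (allyl bromide, CuBr·SMe2 cat.) would give 2-allyl-1,3-bis(methoxymethoxy)benzene F2. Bromination para to one ether oxygen (NBS, MeCN, 0 °C) would give 2-allyl-4-bromo-1,3-bis(methoxymethoxy)benzene F3. Bromine–lithium exchange (n-BuLi, THF, −78 °C) would give [3-allyl-2,4-bis(methoxymethoxy)phenyl]lithium F4, and its addition to 8 would give tert-butyl 5-[3-allyl-2,4-bis(methoxymethoxy)benzoyl]-2,3-dichloropyrrole-1-carboxylate F5. HCl in MeOH at 40 °C would remove both methoxymethyl groups and the N-Boc group to give (3-allyl-2,4-dihydroxyphenyl)(4,5-dichloro-1H-pyrrol-2-yl)methanone F6. Boc2O (3.5 equiv) with DMAP would then protect nitrogen and both phenols at once to give 15.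

Step 11. The α-unsubstituted chloropyrrole may polymerise or oxidise in the hot reaction mixture or during isolation. The fallback does without free 2,3-dichloropyrrole and chlorinates last; it sets out from thioester 19 and comes back at 22. Commercial pyrrole (c1cc[nH]c1) and MeMgCl would give pyrrol-1-ylmagnesium chloride F7. This would C-acylate with 19 (toluene, −78 °C) to give tert-butyl 5-[2,4-bis(tert-butoxycarbonyloxy)-3-[3-oxo-3-(1H-pyrrol-2-yl)propyl]benzoyl]-2,3-dichloropyrrole-1-carboxylate F8. N-Chlorosuccinimide (2 equiv, THF, 0 → 20 °C) would then chlorinate the 4- and 5-positions of the only electron-rich ring to give 22.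

Step 12. The ambident pyrrolyl anion may be acylated on nitrogen, may take a Boc group from the substrate, or an O-Boc group may be lost early and the freed phenoxide may lactonise onto the thioester. The fallback uses a C-metallated, N-protected pyrrole in a cross-coupling; it sets out from 20 and acid 18 and comes back at 23. Boc2O with DMAP would convert 20 into tert-butyl 2,3-dichloropyrrole-1-carboxylate F9. Directed α-lithiation (lithium 2,2,6,6-tetramethylpiperidide, LiNC9H18, THF, −78 °C) would give tert-butyl 2,3-dichloro-5-lithiopyrrole-1-carboxylate F10, and ZnCl2 would turn it into [1-(tert-butoxycarbonyl)-4,5-dichloropyrrol-2-yl]zinc chloride F11. Acid 18 would be converted with 1-chloro-N,N,2-trimethylprop-1-en-1-amine (CH2Cl2, 0 °C) into 3-[2,6-bis(tert-butoxycarbonyloxy)-3-(1-tert-butoxycarbonyl-4,5-dichloropyrrole-2-carbonyl)phenyl]propanoyl chloride F12. A Negishi acylation of F11 with F12 (Pd(PPh3)4, zerovalent palladium, THF, 20 °C) would give tert-butyl 5-[2,4-bis(tert-butoxycarbonyloxy)-3-[3-(1-tert-butoxycarbonyl-4,5-dichloropyrrol-2-yl)-3-oxopropyl]benzoyl]-2,3-dichloropyrrole-1-carboxylate F13. The conditions of step 13 would remove all four Boc groups to give 23.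

Further compounds
F1 | step 6 | [2,6-bis(methoxymethoxy)phenyl]lithium | [Li]c1c(OCOC)cccc1OCOC
F2 | step 6 | 2-allyl-1,3-bis(methoxymethoxy)benzene | C=CCc1c(OCOC)cccc1OCOC
F3 | step 6 | 2-allyl-4-bromo-1,3-bis(methoxymethoxy)benzene | C=CCc1c(OCOC)ccc(Br)c1OCOC
F4 | step 6 | [3-allyl-2,4-bis(methoxymethoxy)phenyl]lithium | C=CCc1c(OCOC)ccc([Li])c1OCOC
F5 | step 6 | tert-butyl 5-[3-allyl-2,4-bis(methoxymethoxy)benzoyl]-2,3-dichloropyrrole-1-carboxylate | C=CCc1c(OCOC)ccc(C(=O)c2cc(Cl)c(Cl)n2C(=O)OC(C)(C)C)c1OCOC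
F6 | step 6 | (3-allyl-2,4-dihydroxyphenyl)(4,5-dichloro-1H-pyrrol-2-yl)methanone | C=CCc1c(O)ccc(C(=O)c2cc(Cl)c(Cl)[nH]2)c1O
F7 | step 11 | pyrrol-1-ylmagnesium chloride | Cl[Mg]n1cccc1
F8 | step 11 | tert-butyl 5-[2,4-bis(tert-butoxycarbonyloxy)-3-[3-oxo-3-(1H-pyrrol-2-yl)propyl]benzoyl]-2,3-dichloropyrrole-1-carboxylate | O=C(CCc1c(OC(=O)OC(C)(C)C)ccc(C(=O)c2cc(Cl)c(Cl)n2C(=O)OC(C)(C)C)c1OC(=O)OC(C)(C)C)c1ccc[nH]1
F9 | step 12 | tert-butyl 2,3-dichloropyrrole-1-carboxylate | CC(C)(C)OC(=O)n1ccc(Cl)c1Cl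
F10 | step 12 | tert-butyl 2,3-dichloro-5-lithiopyrrole-1-carboxylate | [Li]c1cc(Cl)c(Cl)n1C(=O)OC(C)(C)C
F11 | step 12 | [1-(tert-butoxycarbonyl)-4,5-dichloropyrrol-2-yl]zinc chloride | Cl[Zn]c1cc(Cl)c(Cl)n1C(=O)OC(C)(C)C
F12 | step 12 | 3-[2,6-bis(tert-butoxycarbonyloxy)-3-(1-tert-butoxycarbonyl-4,5-dichloropyrrole-2-carbonyl)phenyl]propanoyl chloride | O=C(Cl)CCc1c(OC(=O)OC(C)(C)C)ccc(C(=O)c2cc(Cl)c(Cl)n2C(=O)OC(C)(C)C)c1OC(=O)OC(C)(C)C
F13 | step 12 | tert-butyl 5-[2,4-bis(tert-butoxycarbonyloxy)-3-[3-(1-tert-butoxycarbonyl-4,5-dichloropyrrol-2-yl)-3-oxopropyl]benzoyl]-2,3-dichloropyrrole-1-carboxylate | O=C(CCc1c(OC(=O)OC(C)(C)C)ccc(C(=O)c2cc(Cl)c(Cl)n2C(=O)OC(C)(C)C)c1OC(=O)OC(C)(C)C)c1cc(Cl)c(Cl)n1C(=O)OC(C)(C)C
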